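The data are simulated from invented constants; noise was put on by code.

Product cannot pass the charge, however much catalyst goes in. That is the first extreme, a flask bound by its charge, with starting material as the limiting reagent.

| flask | starting material | free catalyst | added ligand | remark | time |
|---|---|---|---|---|---|
| north-west | 0.96 M (fed, over 80 min) | 0.4 mol% | 62 mM | run made earlier; the fed solution adds 0.20 times the starting volume |  |
| north-east | 0.96 M (fed, over 80 min) | 1.7 mol% | 62 mM | run made earlier; the fed solution adds 0.20 times the starting volume |  |
| summer | 0.96 M (fed, over 80 min) | 2 mol% | 62 mM | the fed solution adds 0.20 times the starting volume | 2.5 h |
| midnight | 0.96 M | 0.6 mol% | 62 mM | everything together at the start, the whole solution of starting material included, so that from the start the volume is larger by 0.20 times the starting volume | 2.5 h |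

| north-west: time / min | north-west: product / % | north-east: time / min | north-east: product / % |
|---|---|---|---|
| 8.00 | 0.7 | 8.00 | 1.3 |
| 15.0 | 1.2 | 15.0 | 4.9 |
| 30.0 | 4.4 | 30.0 | 14.7 |
| 60.0 | 12.2 | 60.0 | 39.0 |
| 120 | 30.0 | 120 | 80.5 |

(readings scatter by 0.3 percentage points)

- charges are per starting volume, the dose included; the dosed solution carries all of it
- percentages count the whole charge, also what has not yet gone in

1. the winner by amount of product, in percent of the starting material charged; "neither" if no more than 2 percentage points parts them (summer / midnight / neither)
2. how much product is there at the end, in percent of the starting material charged: summer
3. how much product is there at the end, in percent of the starting material charged: midnight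

The second extreme is a flask bound by its catalyst, where product climbs in a straight line at a steady pace. Read that pace from the steepest stretch of each run, as product per catalyst per minute, the turnover frequency. North-west reads 0.742 min⁻¹ and north-east 0.476 min⁻¹, so the reading is lower at the higher loading.

Now multiply summer's loading by north-east's pace and invert: 105 min. This is the clearing time, the time the catalyst needs to turn the whole charge over at that pace. Hold it against the time allowed, because control changes hands where the two cross.

Summer's clearing time is longer than its feed of 80 min, so expect starting material to gather during the feed. It is shorter than 2.5 h, so expect summer near the charge extreme, just under full.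

Midnight's loading lies between the two runs, so take both paces. Its clearing time is 225 min to 350 min, longer than 2.5 h. Expect midnight short of the charge, and take the two steady paces as a span, which gives between 42.9 % and 66.7 % at 2.5 h. Lean to the upper end, since its loading stands nearer north-west's.

The forecast names summer as the winner. It gives summer 94 % (89 % to 98 %) and midnight 58 % (48 % to 67 %), on the ground that “the rate flattens as substrate builds”. My reckoning gives spans, not these figures.

The flask gives 92.9 % for summer and 59.4 % for midnight, so summer wins.

    catalyst intermediate A → spent catalyst (k = 9.30 × 10⁻⁵ s⁻¹)
    catalyst intermediate B ⇌ free catalyst + product (K = 0.330 M, k = 0.0690 s⁻¹)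
    catalyst intermediate A ⇌ catalyst intermediate B (K = 8.80, k = 0.0440 s⁻¹)
    starting material + free catalyst → catalyst intermediate A (k = 0.180 M⁻¹ s⁻¹)
    free catalyst + added ligand ⇌ idle complex, settled at all times (K = 36.0 M⁻¹)

Summer has passed the crossing, with a clearing time of 105 min, and ends with 5.9 % of its charge left as starting material. Midnight has not passed it and ends with 40 % left. Apply the same reckoning to a neighbour, summer's flask with 0.5 mol% of free catalyst. Its clearing time is 270 min to 420 min, longer than 2.5 h, so the two steady paces span 35.7 % to 55.6 %. The neighbour gives 45.1 %, with 55 % of its charge left as starting material.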